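## Retrosynthetic overview

1. The C11–O ester bond is cut last. The target comes from (−)-drimenol and caffeic acid carried as its bis-TBS ether.
2. The C7=C8 alkene of drimenol is traced back through a C7 enol triflate to a C7 ketone. The ketone comes from a C7 silyl enol ether whose C11 is still an acyl oxazolidinone.
3. Feature that carries the plan (drimane numbering): in ring B (C5–C10) the bonds C5–C10 and C8–C9 lie para to each other, and ring A (C10–C1–C2–C3–C4–C5, gem-dimethyl C4) is a four-carbon bridge between C10 and C5. The decalin is therefore the retron of a 1,7,9-decatriene intramolecular [4+2], with C9=C10 (activated by C11) as dienophile and C5=C6–C7=C8 as diene.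
4. Ring order: rings A and B are closed together in that one step from an acyclic trienimide. No carbocycle is made before or after it.
5. The triene is assembled at C5=C6 (HWE olefination) and at C1–C10 (stereospecific B-alkyl Suzuki coupling of an (E)-enol triflate). The building blocks are 2,2-dimethylpent-4-enal, ethyl acetoacetate, diethyl (2-oxobutyl)phosphonate and (S)-4-benzyloxazolidin-2-one.

Key step: step 9

Assumption: drimane numbering is applied to all intermediates, the acyclic ones included; C8, which is stereogenic only between the cycloadduct and the enol triflate, is drawn as the epimer expected at each stage.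

## Route

Step 1
Reactants: 1 2,2-dimethylpent-4-enal
Product: 2 2-(2-methylpent-4-en-2-yl)-1,3-dioxolane
Conditions: HOCH2CH2OH, p-TsOH (cat.), cyclohexane, Dean–Stark, reflux
Reagents that add atoms: ethylene glycol, OCCO
Why: Acid-catalysed acetalisation driven by azeotropic removal of water; the α-quaternary aldehyde cannot enolise, and the dioxolane shields C5 from the borane, the hydroxide and the acyl-transfer chemistry that follow.

Step 2
Reactants: 3 ethyl acetoacetate
Product: 4 ethyl (2E)-3-(trifluoromethylsulfonyloxy)but-2-enoate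
Conditions: Tf2O, aq. Me4NOH, hexanes, 5 °C
Reagents that add atoms: triflic anhydride, O=S(=O)(OS(=O)(=O)C(F)(F)F)C(F)(F)F
Why: O-Sulfonylation of a β-keto ester enolate under two-phase Schotten–Baumann-type conditions; with the non-coordinating Me4N+ counter-ion the enolate reacts from its open, dipole-minimised form and not from a metal chelate, so the triflate ends trans to the ester, which places the methyl group (future C15) cis to the carbonyl carbon (future C11).

Step 3
Reactants: 2 2-(2-methylpent-4-en-2-yl)-1,3-dioxolane; 4 ethyl (2E)-3-(trifluoromethylsulfonyloxy)but-2-enoate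
Product: 6 ethyl (2E)-7-(1,3-dioxolan-2-yl)-3,7-dimethyloct-2-enoate, via B-alkyl-9-BBN adduct 5 (not isolated)
Conditions: 9-BBN-H, THF, 0→23 °C; then 4, PdCl2(dppf) (5 mol %), K3PO4 (3 M aq.), DMF, 23→50 °C
Reagents that add atoms: 9-borabicyclo[3.3.1]nonane, [H]B1C2CCCC1CCC2 (boron and its ring stand in 5 only; 6 keeps one hydrogen from it)
Why: Anti-Markovnikov hydroboration of the only alkene followed by B-alkyl Suzuki–Miyaura coupling, which makes C1–C10; oxidative addition of zerovalent palladium to the vinyl triflate and reductive elimination both proceed with retention, so the (E) geometry of C9=C10 is inherited from 4 and does not depend on the modest selectivity of a methyl ketone olefination.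

Step 4
Reactants: 6 ethyl (2E)-7-(1,3-dioxolan-2-yl)-3,7-dimethyloct-2-enoate
Product: 7 (2E)-7-(1,3-dioxolan-2-yl)-3,7-dimethyloct-2-enoic acid
Conditions: LiOH·H2O, THF–MeOH–H2O, 50 °C; then 1 M HCl to pH 4, 0 °C
Reagents that add atoms: lithium hydroxide, [Li+].[OH-]
Why: Saponification of the conjugated ester; the dioxolane is inert to hydroxide, the short cold acidification spares it, and the trisubstituted alkene stays conjugated and (E).

Step 5
Reactants: 7 (2E)-7-(1,3-dioxolan-2-yl)-3,7-dimethyloct-2-enoic acid; 8 (S)-4-benzyloxazolidin-2-one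
Product: 10 (S)-4-benzyl-3-[(2E)-7-(1,3-dioxolan-2-yl)-3,7-dimethyloct-2-enoyl]oxazolidin-2-one, via mixed pivalic anhydride 9 (not isolated)
Conditions: PivCl, Et3N, THF, −20 °C; then LiCl, 8, −20→23 °C
Reagents that add atoms: pivaloyl chloride, CC(C)(C)C(=O)Cl (its acyl group stands in 9 only)
Why: N-Acylation of the oxazolidinone through a mixed pivalic anhydride (LiCl/Et3N variant), in which the tert-butyl group steers attack to the enoyl carbonyl; the stereocentre of the auxiliary is brought in with 8 and is not touched.

Step 6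
Reactants: 10 (S)-4-benzyl-3-[(2E)-7-(1,3-dioxolan-2-yl)-3,7-dimethyloct-2-enoyl]oxazolidin-2-one
Product: 11 (S)-4-benzyl-3-[(2E)-3,7,7-trimethyl-8-oxooct-2-enoyl]oxazolidin-2-one
Conditions: 1 M aq. HCl, THF, 23→40 °C
Reagents that add atoms: water, O
Why: Acid hydrolysis of the acetal; the imide and the conjugated alkene tolerate dilute aqueous acid, and the aldehyde released has no α-hydrogen to epimerise or aldolise.

Step 7
Reactants: 11 (S)-4-benzyl-3-[(2E)-3,7,7-trimethyl-8-oxooct-2-enoyl]oxazolidin-2-one; 12 diethyl (2-oxobutyl)phosphonate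
Product: 13 (S)-4-benzyl-3-[(2E,8E)-3,7,7-trimethyl-10-oxododeca-2,8-dienoyl]oxazolidin-2-one
Conditions: LiCl, i-Pr2NEt, MeCN, 23 °C
Reagents that add atoms: none
Why: Horner–Wadsworth–Emmons olefination under Masamune–Roush conditions, making C5=C6; the LiCl/amine base pair is too mild to cleave or deconjugate the imide, and a stabilised ketophosphonate with an α-branched aldehyde gives the (E)-enone.

Step 8
Reactants: 13 (S)-4-benzyl-3-[(2E,8E)-3,7,7-trimethyl-10-oxododeca-2,8-dienoyl]oxazolidin-2-one
Product: 14 (S)-4-benzyl-3-[(2E,8E,10Z)-10-(tert-butyldimethylsilyloxy)-3,7,7-trimethyldodeca-2,8,10-trienoyl]oxazolidin-2-one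
Conditions: TBSOTf, Et3N, CH2Cl2, −78→0 °C
Reagents that add atoms: tert-butyldimethylsilyl triflate, CC(C)(C)[Si](C)(C)OS(=O)(=O)C(F)(F)F
Why: Soft enolisation with a silyl triflate and an amine; C8 is the only enolisable position of the enone because C6 is vinylic and C4 is quaternary, the ketone is silylated far faster than the imide, and the methyl group turns away from the alkenyl residue, which gives the (Z)-enol ether with C12 pointing outward on the s-cis diene.

Step 9
Reactants: 14 (S)-4-benzyl-3-[(2E,8E,10Z)-10-(tert-butyldimethylsilyloxy)-3,7,7-trimethyldodeca-2,8,10-trienoyl]oxazolidin-2-one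
Product: 16 trans-fused cycloadduct (S)-4-benzyl-3-{[(1S,2R,4aS,8aS)-3-(tert-butyldimethylsilyloxy)-2,5,5,8a-tetramethyl-1,2,4a,5,6,7,8,8a-octahydronaphthalen-1-yl]carbonyl}oxazolidin-2-one (5α-H; 8β-CH3; 9β-acyl; 10β-CH3), via dimethylaluminium chelate 15 (not isolated)
Conditions: Me2AlCl (2 equiv), CH2Cl2 (0.005 M), −30→0 °C; Et3N, then aq. NaHCO3
Reagents that add atoms: dimethylaluminium chloride, C[Al](C)Cl (its atoms stand in 15 only)
Why: Proposed new method: chelate-controlled, Lewis acid-promoted intramolecular Diels–Alder reactions of (E)-trienoyl oxazolidinones are the closest known reaction type, but they have been shown for β-monosubstituted enoyl units and alkyl dienes, not for a β,β-disubstituted C9=C10 unit that creates quaternary C10 or for a 2-silyloxydiene partner. Excess Me2AlCl ionises the imide complex to the cationic six-membered chelate 15 (counter-ion Me2AlCl2−), whose very low LUMO is meant to pay for the extra β-methyl group, and a concerted but asynchronous [4+2] follows in which C5–C10 runs ahead of C8–C9. Ring B closes as the cyclohexene of the cycloaddition and ring A as the six-membered tether ring C10–C1–C2–C3–C4–C5 in a chair-like fold that the gem-dimethyl group at C4 favours (Thorpe–Ingold effect). Regiochemistry is fixed by the four-carbon tether alone and runs against the polarity of the diene, since the nucleophilic enol ether carbon C8 must bond to the α-carbon C9: the silyloxy group therefore only lifts the HOMO and later delivers the C7 ketone, a stepwise Mukaiyama–Michael route cannot reach 16 (C8 to C10 attack would need a nine-membered ring), and its intermolecular version is held down by high dilution. C9 and C10 are set by the benzyl group, which covers the C9 Re face of the s-cis chelate so that the diene adds to the Si face, while suprafacial addition to the (E)-alkene keeps C11 cis to C15. C5 follows from the transition state with the imide carbonyl endo and the tether exo (C4 ends cis to C15, so H5 is trans to C15 and the decalin is trans-fused), C8 from the outward methyl group of the (Z)-enol ether, which ends cis to C11, and the facial, endo and chemoselectivity that the step needs rest on the auxiliary, on the chelated carbonyl and on the robust TBS ether together with proton-scavenging Me2AlCl.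

Step 10
Reactants: 16 trans-fused cycloadduct
Product: 17 [(1S,2R,4aS,8aS)-3-(tert-butyldimethylsilyloxy)-2,5,5,8a-tetramethyl-1,2,4a,5,6,7,8,8a-octahydronaphthalen-1-yl]methanol
Conditions: LiBH4, Et2O–THF, 0→23 °C
Reagents that add atoms: none
Why: Reductive cleavage of an N-acyl oxazolidinone with LiBH4, hydride adding twice to the lithium-activated exocyclic carbonyl; the conditions do not enolise C9, the silyl enol ether keeps C7 out of reach of the hydride, and the auxiliary is recovered.

Step 11
Reactants: 17 C11 alcohol with C7 silyl enol ether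
Product: 18 (3S,4S,4aS,8aS)-4-(hydroxymethyl)-3,4a,8,8-tetramethyloctahydronaphthalen-2(1H)-one (11-hydroxydriman-7-one; 8α-CH3 equatorial)
Conditions: 1 M aq. HCl, THF, 23 °C
Reagents that add atoms: none
Why: Acid hydrolysis of the silyl enol ether by protonation at C6; under the same acid the axial 8β-methyl group, which is syn-diaxial to C15, should equilibrate through the enol to the equatorial 8α position, a point without consequence since C8 becomes sp2 in step 13.

Step 12
Reactants: 18 11-hydroxydriman-7-one
Product: 19 11-(tert-butyldimethylsilyloxy)driman-7-one (5α-H; 8α-CH3; 9β-CH2OTBS; 10β-CH3)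
Conditions: TBSCl, imidazole, DMF, 23 °C
Reagents that add atoms: tert-butyldimethylsilyl chloride, CC(C)(C)[Si](C)(C)Cl
Why: Standard silylation of a primary alcohol, needed because the free hydroxyl group would quench the amide base and be sulfonylated in the next step; the ketone is left alone by imidazole.

Step 13
Reactants: 19 11-(tert-butyldimethylsilyloxy)driman-7-one
Product: 21 11-(tert-butyldimethylsilyloxy)drim-7-en-7-yl triflate (5α-H; 9β-CH2OTBS; 10β-CH3), via bromomagnesium enolate 20 (not isolated)
Conditions: i-Pr2NMgBr (from EtMgBr + i-Pr2NH), Et2O, 23 °C, equilibration; then PhNTf2, 23→35 °C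
Reagents that add atoms: N-phenylbis(trifluoromethanesulfonimide), O=S(=O)(N(c1ccccc1)S(=O)(=O)C(F)(F)F)C(F)(F)F; bromomagnesium diisopropylamide, CC(C)N([Mg]Br)C(C)C (MgBr stands in 20 only)
Why: Regioselective enol triflate synthesis by trapping a thermodynamic enolate; the magnesium amide lets the enolates equilibrate by proton exchange towards the more substituted C7=C8 isomer (axial H8 is well aligned), and PhNTf2 sulfonylates oxygen without disturbing the silyl ether or C9.

Step 14
Reactants: 21 11-(tert-butyldimethylsilyloxy)drim-7-en-7-yl triflate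
Product: 22 (−)-drimenol tert-butyldimethylsilyl ether
Conditions: Pd(OAc)2 (5 mol %), PPh3 (10 mol %), HCO2H, n-Bu3N, DMF, 60 °C
Reagents that add atoms: none
Why: Palladium-catalysed formate reduction of an enol triflate; zerovalent palladium formed from Pd(OAc)2 and PPh3 inserts into the C7–O bond, formate exchange and loss of CO2 give a palladium hydride, and reductive elimination puts hydrogen on C7 with the double bond fixed at C7=C8.

Step 15
Reactants: 22 (−)-drimenol tert-butyldimethylsilyl ether
Product: 23 (−)-drimenol [(1S,4aS,8aS)-2,5,5,8a-tetramethyl-1,4,4a,5,6,7,8,8a-octahydronaphthalen-1-yl]methanol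
Conditions: n-Bu4NF, THF, 23 °C
Reagents that add atoms: none
Why: Fluoride cleavage of the alkyl silyl ether, driven by the Si–F bond; nothing else in 22 reacts, and comparison of 23 with the known natural alcohol checks relative and absolute configuration before the last two steps.

Step 16
Reactants: 24 caffeic acid
Product: 26 (E)-3-[3,4-bis(tert-butyldimethylsilyloxy)phenyl]acrylic acid, via tris-TBS caffeate 25 (not isolated)
Conditions: TBSCl, imidazole, DMF, 23 °C; then AcOH–THF–H2O, 23 °C
Reagents that add atoms: tert-butyldimethylsilyl chloride, CC(C)(C)[Si](C)(C)Cl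
Why: Exhaustive silylation of both phenols and the acid followed by selective hydrolysis of the far more labile silyl ester; masking the catechol prevents its acylation and oxidation during the coupling.

Step 17
Reactants: 23 (−)-drimenol; 26 (E)-3-[3,4-bis(tert-butyldimethylsilyloxy)phenyl]acrylic acid
Product: 27 (−)-drimenyl (E)-3-[3,4-bis(tert-butyldimethylsilyloxy)phenyl]acrylate
Conditions: EDC·HCl, DMAP, CH2Cl2, 0→23 °C
Reagents that add atoms: none
Why: Steglich-type carbodiimide esterification; DMAP forms the acylpyridinium ion that the hindered, neopentyl-like C11 alcohol can still attack, no stereocentre is involved and the (E)-cinnamate geometry is retained.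

Step 18
Reactants: 27 (−)-drimenyl (E)-3-[3,4-bis(tert-butyldimethylsilyloxy)phenyl]acrylate
Product: 28 CNP0265201.1, (−)-drimenyl caffeate (5S,9S,10S in drimane numbering)
Conditions: n-Bu4NF, AcOH, THF, 0 °C
Reagents that add atoms: none
Why: Fluoride cleavage of the two aryl silyl ethers, buffered by acetic acid so that the phenoxides are protonated at once and neither ester cleavage nor catechol oxidation sets in; the trisubstituted alkene and the three stereocentres are not affected.

## Compound list

1 | 2,2-dimethylpent-4-enal | C=CCC(C)(C)C=O | starting material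
2 | 2-(2-methylpent-4-en-2-yl)-1,3-dioxolane | C=CCC(C)(C)C1OCCO1 | intermediate
3 | ethyl acetoacetate | CCOC(=O)CC(C)=O | starting material
4 | ethyl (2E)-3-(trifluoromethylsulfonyloxy)but-2-enoate | CCOC(=O)/C=C(\C)OS(=O)(=O)C(F)(F)F | intermediate
5 | 9-[4-(1,3-dioxolan-2-yl)-4-methylpentyl]-9-borabicyclo[3.3.1]nonane | O1CCOC1C(C)(C)CCCB1C2CCCC1CCC2 | intermediate
6 | ethyl (2E)-7-(1,3-dioxolan-2-yl)-3,7-dimethyloct-2-enoate | CCOC(=O)/C=C(\C)CCCC(C)(C)C1OCCO1 | intermediate
7 | (2E)-7-(1,3-dioxolan-2-yl)-3,7-dimethyloct-2-enoic acid | OC(=O)/C=C(\C)CCCC(C)(C)C1OCCO1 | intermediate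
8 | (S)-4-benzyloxazolidin-2-one | O=C1N[C@@H](Cc2ccccc2)CO1 | starting material
9 | (2E)-7-(1,3-dioxolan-2-yl)-3,7-dimethyloct-2-enoic pivalic anhydride | CC(C)(C)C(=O)OC(=O)/C=C(\C)CCCC(C)(C)C1OCCO1 | intermediate
10 | (S)-4-benzyl-3-[(2E)-7-(1,3-dioxolan-2-yl)-3,7-dimethyloct-2-enoyl]oxazolidin-2-one | O=C1OC[C@H](Cc2ccccc2)N1C(=O)/C=C(\C)CCCC(C)(C)C1OCCO1 | intermediate
11 | (S)-4-benzyl-3-[(2E)-3,7,7-trimethyl-8-oxooct-2-enoyl]oxazolidin-2-one | O=C1OC[C@H](Cc2ccccc2)N1C(=O)/C=C(\C)CCCC(C)(C)C=O | intermediate
12 | diethyl (2-oxobutyl)phosphonate | CCC(=O)CP(=O)(OCC)OCC | starting material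
13 | (S)-4-benzyl-3-[(2E,8E)-3,7,7-trimethyl-10-oxododeca-2,8-dienoyl]oxazolidin-2-one | O=C1OC[C@H](Cc2ccccc2)N1C(=O)/C=C(\C)CCCC(C)(C)/C=C/C(=O)CC | intermediate
14 | (S)-4-benzyl-3-[(2E,8E,10Z)-10-(tert-butyldimethylsilyloxy)-3,7,7-trimethyldodeca-2,8,10-trienoyl]oxazolidin-2-one | O=C1OC[C@H](Cc2ccccc2)N1C(=O)/C=C(\C)CCCC(C)(C)/C=C/C(O[Si](C)(C)C(C)(C)C)=C/C | intermediate
15 | cationic dimethylaluminium chelate of 14 (both imide oxygens on Al), dichlorodimethylaluminate salt | C[Al-]1(C)[O+]=C(/C=C(\C)CCCC(C)(C)/C=C/C(O[Si](C)(C)C(C)(C)C)=C/C)N2C(=[O+]1)OC[C@@H]2Cc1ccccc1.C[Al-](C)(Cl)Cl | intermediate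
16 | trans-fused cycloadduct, C7 silyl enol ether, C11 imide (1S,2R,4aS,8aS; auxiliary S) | C[C@H]1C(O[Si](C)(C)C(C)(C)C)=C[C@H]2C(C)(C)CCC[C@]2(C)[C@H]1C(=O)N1C(=O)OC[C@@H]1Cc1ccccc1 | intermediate
17 | [(1S,2R,4aS,8aS)-3-(tert-butyldimethylsilyloxy)-2,5,5,8a-tetramethyl-1,2,4a,5,6,7,8,8a-octahydronaphthalen-1-yl]methanol | C[C@H]1C(O[Si](C)(C)C(C)(C)C)=C[C@H]2C(C)(C)CCC[C@]2(C)[C@H]1CO | intermediate
18 | (3S,4S,4aS,8aS)-4-(hydroxymethyl)-3,4a,8,8-tetramethyloctahydronaphthalen-2(1H)-one | C[C@@H]1C(=O)C[C@H]2C(C)(C)CCC[C@]2(C)[C@H]1CO | intermediate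
19 | 11-(tert-butyldimethylsilyloxy)driman-7-one (8α-CH3) | C[C@@H]1C(=O)C[C@H]2C(C)(C)CCC[C@]2(C)[C@H]1CO[Si](C)(C)C(C)(C)C | intermediate
20 | bromomagnesium C7=C8 enolate of 19 | CC1=C(O[Mg]Br)C[C@H]2C(C)(C)CCC[C@]2(C)[C@H]1CO[Si](C)(C)C(C)(C)C | intermediate
21 | 11-(tert-butyldimethylsilyloxy)drim-7-en-7-yl triflate | CC1=C(OS(=O)(=O)C(F)(F)F)C[C@H]2C(C)(C)CCC[C@]2(C)[C@H]1CO[Si](C)(C)C(C)(C)C | intermediate
22 | (−)-drimenol tert-butyldimethylsilyl ether | CC1=CC[C@H]2C(C)(C)CCC[C@]2(C)[C@H]1CO[Si](C)(C)C(C)(C)C | intermediate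
23 | (−)-drimenol | CC1=CC[C@H]2C(C)(C)CCC[C@]2(C)[C@H]1CO | intermediate
24 | caffeic acid | O=C(O)/C=C/c1ccc(O)c(O)c1 | starting material
25 | tert-butyldimethylsilyl (E)-3-[3,4-bis(tert-butyldimethylsilyloxy)phenyl]acrylate | CC(C)(C)[Si](C)(C)OC(=O)/C=C/c1ccc(O[Si](C)(C)C(C)(C)C)c(O[Si](C)(C)C(C)(C)C)c1 | intermediate
26 | (E)-3-[3,4-bis(tert-butyldimethylsilyloxy)phenyl]acrylic acid | OC(=O)/C=C/c1ccc(O[Si](C)(C)C(C)(C)C)c(O[Si](C)(C)C(C)(C)C)c1 | intermediate
27 | (−)-drimenyl (E)-3-[3,4-bis(tert-butyldimethylsilyloxy)phenyl]acrylate | CC1=CC[C@H]2C(C)(C)CCC[C@]2(C)[C@H]1COC(=O)/C=C/c1ccc(O[Si](C)(C)C(C)(C)C)c(O[Si](C)(C)C(C)(C)C)c1 | intermediate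
28 | CNP0265201.1, (−)-drimenyl caffeate | CC1=CC[C@H]2C(C)(C)CCC[C@]2(C)[C@H]1COC(=O)/C=C/c1ccc(O)c(O)c1 | target

## Counts

Total step count: 18.
Longest linear sequence: 16 (steps 1, 3–15, 17 and 18).

## Steps most likely to fail

**Step 9 (labelled step).**

What may go wrong:
- The cycloaddition may be too slow. The β-methyl group twists and shields the chelated enoyl unit. C5 sits next to quaternary C4 and is not the electron-rich end of the diene.
- Three processes can then take over: Lewis acid-induced loss of the silyl enol ether, intermolecular conjugate addition through C8, and leakage into the tether-endo (cis-fused) transition state.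

Fallback: this uses known chemistry, namely the thermal intramolecular Diels–Alder reaction of an activated 1,7,9-decatrienoate, a class that includes dienophiles with a methyl group on the internal carbon, followed by classical resolution. It sets out from ester 6 and gives up both the Lewis acid and the auxiliary. Hydrolysis of the dioxolane (aq. HCl, THF) gives the aldehyde ester F1. Olefination with 12 (LiCl, i-Pr2NEt, MeCN) gives the enone ester F2, and TBSOTf/Et3N gives the silyloxy triene ester F3. Heating in toluene (BHT, sealed tube, 160–180 °C), with the small ester as the endo group, should give the racemic trans-fused ester F4. LiAlH4 then gives 17 together with its enantiomer F5. Esterification of this racemate with (S)-2-methoxy-2-phenylacetic acid (DCC, DMAP) gives the O-methylmandelate of 17 F6 and the O-methylmandelate of the enantiomer F7, which are separated by chromatography. LiAlH4 on F6 comes back to the route at 17.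

**Step 13.**

What may go wrong:
- Equilibration of the magnesium enolate may stay incomplete, so that part of the sulfonylation takes place on the C6 side.
- O-Sulfonylation of a tetrasubstituted enolate may be sluggish.

Fallback: this sets out from 19 and replaces enolate regiocontrol by stereoelectronic control of an E2 elimination. LiBH(s-Bu)3 (THF, −78 °C) attacks C7 from the equatorial side and gives the axial 7α-alcohol F8. POCl3 in pyridine then removes it by anti elimination, in which the axial tertiary H8 is lost in preference (Zaitsev orientation). This comes back to the route at 22 and makes step 14 unnecessary.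

**Step 10.**

What may go wrong:
- The exocyclic carbonyl is flanked by quaternary C10 and by the C8 methyl group. Hydride may therefore attack the ring carbamate carbonyl and open the oxazolidinone instead of releasing it.

Fallback: this sets out from 16. EtSLi (from EtSH and n-BuLi, THF, 0 °C) is a small, soft nucleophile known to cleave hindered imides at the exocyclic carbonyl. It gives the S-ethyl thioester F9, which LiAlH4 (Et2O, 0 °C) reduces, coming back to the route at 17.

## Further compounds

F1 | step 9 | aldehyde ester, ethyl (2E)-3,7,7-trimethyl-8-oxooct-2-enoate | CCOC(=O)/C=C(\C)CCCC(C)(C)C=O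
F2 | step 9 | enone ester, ethyl (2E,8E)-3,7,7-trimethyl-10-oxododeca-2,8-dienoate | CCOC(=O)/C=C(\C)CCCC(C)(C)/C=C/C(=O)CC
F3 | step 9 | silyloxy triene ester, ethyl (2E,8E,10Z)-10-(tert-butyldimethylsilyloxy)-3,7,7-trimethyldodeca-2,8,10-trienoate | CCOC(=O)/C=C(\C)CCCC(C)(C)/C=C/C(O[Si](C)(C)C(C)(C)C)=C/C
F4 | step 9 | racemic trans-fused ester (one enantiomer drawn) | C[C@H]1C(O[Si](C)(C)C(C)(C)C)=C[C@H]2C(C)(C)CCC[C@]2(C)[C@H]1C(=O)OCC
F5 | step 9 | enantiomer of 17 | C[C@@H]1C(O[Si](C)(C)C(C)(C)C)=C[C@@H]2C(C)(C)CCC[C@@]2(C)[C@@H]1CO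
F6 | step 9 | (S)-O-methylmandelate of 17 | C[C@H]1C(O[Si](C)(C)C(C)(C)C)=C[C@H]2C(C)(C)CCC[C@]2(C)[C@H]1COC(=O)[C@@H](OC)c1ccccc1
F7 | step 9 | (S)-O-methylmandelate of the enantiomer of 17 | C[C@@H]1C(O[Si](C)(C)C(C)(C)C)=C[C@@H]2C(C)(C)CCC[C@@]2(C)[C@@H]1COC(=O)[C@@H](OC)c1ccccc1
F8 | step 13 | axial 7α-alcohol, 11-(tert-butyldimethylsilyloxy)driman-7α-ol (8α-CH3) | C[C@@H]1[C@H](O)C[C@H]2C(C)(C)CCC[C@]2(C)[C@H]1CO[Si](C)(C)C(C)(C)C
F9 | step 10 | S-ethyl thioester of the cycloadduct acid | C[C@H]1C(O[Si](C)(C)C(C)(C)C)=C[C@H]2C(C)(C)CCC[C@]2(C)[C@H]1C(=O)SCC
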